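At 40 °C grey and green differ in time, so put the clocks of this flask in order, shortest first.

| setting | larch | cedar | grey | green |
|---|---|---|---|---|
| starting material | 0.050 M | 0.050 M | 0.050 M | 0.050 M |
| partner | 0.077 M | 0.12 M | 0.0550 M | 0.0550 M |
| temperature | 25 °C | 40 °C | 40 °C | 40 °C |
| remark | run made earlier | run made earlier |  |  |
| time |  |  | 15 min | 50 min |

| run | time / min | target / % |
|---|---|---|
| larch | 3.00 | 0.6 |
| larch | 8.00 | 2.1 |
| larch | 12.0 | 3.4 |
| larch | 20.0 | 34.4 |
| larch | 30.0 | 55.9 |
| larch | 40.0 | 47.8 |
| cedar | 1.33 | 1.4 |
| cedar | 4.00 | 12.6 |
| cedar | 6.00 | 45.8 |
| cedar | 10.0 | 33.7 |
| cedar | 15.0 | 11.0 |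
| cedar | 20.0 | 3.8 |

(standard deviation of a reading: 1 percentage point)

* which of the two ends with the higher amount of target, in percent of the starting material charged ("neither" if they lie within 2 percentage points) (grey / green / neither)
* target at the end, in percent of the starting material charged, grey
* target at the end, in percent of the starting material charged, green

- the numbers in the tables scatter by 1 percentage point (one standard deviation)

The first clock is the loss of target. After its top reading in the cedar run, the target falls by a factor of 3.06 over the first 5.00 min, then by 2.89 over the next 5.00 min. Equal times divide it about equally, so in the cedar run the loss reads as first order in the target. From this I carry the target half-life, the time in which loss cuts the target by a factor of 2.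

loss constant = ln(reading at 10.0 min / reading at 20.0 min) / time between = 0.218 min⁻¹

target half-life = ln(2) / loss constant = 3.18 min

The next clock is the wait before the rise. Cedar's top reading stands at 6.00 min. If you stretch that wait inversely with partner, which is my assumption, grey and green reach their top near 13.1 min, longer than the target half-life.

The asked times come last. Grey stops 0.597 half-lives after that top, so I expect it near its peak, below cedar's 45.8%. Green stops 11.6 half-lives after it, and on this reckoning even cedar's top reading would shrink to 0.0145%. So my reckoning says grey ends higher. The risk is that the cedar readings, taken with partner in excess, do not show whether the loss needs partner.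

The forecast parts from me here. It says green, with 42% for grey and 65% for green, reasoning that “partner is nearly exhausted once the starting material is used, so the loss should stall”.

The flask gives grey: 20.3% in grey and 0.158% in green.

    starting material + partner → target (k = 1.09 × 10⁻⁴ M⁻¹ s⁻¹, Ea = 63.0 kJ mol⁻¹)
    target → over-reaction product (k = 0.00403 s⁻¹, Ea = 93.0 kJ mol⁻¹)
    starting material + partner + target → 2 target (k = 4.65 M⁻² s⁻¹, Ea = 48.0 kJ mol⁻¹)
    (constants at 40 °C)

Grey still held 95.5% starting material and 3.08% target at 7.50 min. By 15 min it held 56.0% starting material and 23.7% over-reaction product, with target made 1.98 times faster than used up at 11.5 min and 1.07 times at the end. From green's 7.85% target at 25.0 min, the target half-life leaves 0.0335%, but green holds more, 0.158%, with 28.2% starting material and 34.7% partner still there. The neighbour of grey with 0.093 M partner holds 18.2% target at 15.0 min against the 11.0% read in cedar, which, reckoned with the loss constant, equals a delay of about 2.31 min.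

Readings and results were computed with made-up constants.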